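The numbers come from no measurement; what happens was integrated by code.

Starting material turns into intermediate on its own, the easy step, with a half-life of 3.6 min.

in all of them: first nucleophile 0.900 equiv

| flask | starting material | second nucleophile | time | remark |
|---|---|---|---|---|
| Sunday's | 0.19 M | 1.20 equiv | 4.0 min | everything together in a closed stirred flask, run for 4.0 min |
| Monday's | 0.19 M | 1.20 equiv |  | a single well-mixed tank run continuously and read at steady state, 4.0 min in it on average |
| Saturday's | 0.19 M | 1.20 equiv (fed, over 3.20 min) | 4.0 min | a stirred flask in which second nucleophile is dosed at a steady rate over 3.20 min without added volume, worked up at 4.0 min |
| Tuesday's | 0.19 M (fed, over 3.20 min) | 1.20 equiv | 4.0 min | a stirred flask in which starting material is dosed at a steady rate over 3.20 min without added volume, worked up at 4.0 min |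

* the set-up with the highest share of target in all that became target or other capture product or over-reaction product, at the outlet or at the end ("none" if the first two lie within 2 percentage points) (Sunday's / Monday's / Saturday's / Tuesday's / none)
* share of target in all that became target or other capture product or over-reaction product, at the outlet or at the end, Sunday's
* share of target in all that became target or other capture product or over-reaction product, at the outlet or at the end, Monday's
* share of target in all that became target or other capture product or over-reaction product, at the outlet or at the end, Saturday's
* share of target in all that became target or other capture product or over-reaction product, at the outlet or at the end, Tuesday's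

- the stated concentrations are those of everything mixed, before any reaction; amounts are the same in each set-up
- the feed brings no volume worth counting
- run time (Sunday's): 4.0 min

Would intermediate collect? On Sunday's charges, capture by second nucleophile gives it a half-life of 0.52 s, much shorter than 3.6 min. So I expected capture as fast as it formed, with its formation the rate-limiting step.

Where would it go? Let kT be the constant of capture by first nucleophile, 1.1 M⁻¹ s⁻¹, and kQ that of capture by second nucleophile, 5.9 M⁻¹ s⁻¹. I divided one capture rate by the other, so intermediate and time dropped out. That left r = kT[first nucleophile]/(kQ[second nucleophile]), the split ratio, a selectivity factor. The charges give r = 0.140, so target takes r/(1+r) = 12.3% of what is captured. I took that for Sunday's, Monday's and Tuesday's.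

What does dosing change? In Saturday's, the delivered second nucleophile averages half its charge during the feed. Doubling r for the whole run gave my estimate of 21.9%, more than 12.3%.

Would target survive? On Sunday's charges its half-life by over-reaction is 3.4 min, shorter than the run of 4.0 min, so I expected final shares of target below my figures. I committed to Saturday's as best.

The forecast named Saturday's, with 11.3% for Sunday's, 10.2% for Monday's, 23% for Saturday's and 11.3% for Tuesday's. Its grounds: “only dosing the second nucleophile holds that ratio in the target's favour”.

The simulation gave Saturday's as best, with 10.8%, 10.3%, 22.8% and 10.9% in the same order.

    starting material → intermediate (k1 = 0.0032 s⁻¹)
    first nucleophile + intermediate → target (k2 = 1.1 M⁻¹ s⁻¹)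
    second nucleophile + intermediate → other capture product (k3 = 5.9 M⁻¹ s⁻¹)
    second nucleophile + target → over-reaction product (k4 = 0.015 M⁻¹ s⁻¹)

Counting over-reaction product with target, Saturday's captured 30.6% as target, not 21.9%, so the closeness of 21.9% to 22.8% is no check. The neighbour is Saturday's with 3.00 equiv of second nucleophile. There r falls to 0.0559, and doubling it gives a share of 10.1%. That flask gave 6.72%, or 16.4% with over-reaction product counted back. At 4.00 min it held 3.60% target and 5.20% over-reaction product, each in percent of the starting material charged.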